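(The runs were generated by integration for substances that don't exist; noise was put on by code.)

Which reagent does the flask hold in the smaller amount? The partner: 0.840 M against 1.2 M of starting material.

| flask | starting material | partner | free catalyst | remark | time |
|---|---|---|---|---|---|
| dawn | 1.2 M | 0.56 M | 26 mM | run made earlier |  |
| winter | 1.2 M | 1.3 M | 26 mM | run made earlier |  |
| noon | 1.2 M | 0.84 M | 52 mM | run made earlier |  |
| flask | 1.2 M | 0.840 M | 26 mM |  | 40 min |

| run | time / min | starting material / % | target / % | catalyst intermediate A / % |
|---|---|---|---|---|
| dawn | 4.00 | 54 | 46 | 3 |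
| dawn | 6.00 | 48 | 45 | 3 |
| dawn | 10.0 | 51 | 46 | 1 |
| dawn | 20.0 | 52 | 47 | 2 |
| dawn | 30.0 | 48 | 47 | 3 |
| dawn | 50.0 | 50 | 48 | 1 |
| winter | 3.00 | 41 | 56 | 0 |
| winter | 10.0 | 1 | 101 | 1 |
| winter | 15.0 | 2 | 101 | 0 |
| winter | 25.0 | 0 | 102 | 0 |
| winter | 40.0 | 1 | 101 | 0 |
| winter | 50.0 | 1 | 102 | 0 |
| noon | 4.00 | 27 | 68 | 4 |
| noon | 8.00 | 25 | 72 | 4 |
| noon | 15.0 | 26 | 70 | 6 |
| noon | 25.0 | 25 | 68 | 1 |
| noon | 50.0 | 25 | 72 | 4 |

(readings scatter by 1.5 percentage points)

- share of the starting material used up at 40 min
- target at 40 min, in percent of the starting material charged
- catalyst intermediate A at 40 min, in percent of the starting material charged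



What does a balance of the partner say? If each target takes one partner, target stops when the partner charge has been used. Here 70.0 % is the partner ceiling, c(partner) over c(starting material), the yield set by the limiting reagent.

Do the runs support that? The dawn run has a ceiling of 46.7 % and reads 47 % of target. The noon run has a ceiling of 70.0 % and reads 72 % and 68 %, on either side of it, and a reading scatters by 1.5 percentage points.

But the noon run had twice the flask's catalyst. Will the flask get there in time? The dawn run, with the flask's catalyst and less partner, is level by 4.00 min. The winter run, with the same catalyst and more partner, reads 101 % of target at 10.0 min. So I expect the flask to be level well before 40 min.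

Then why not equate conversion with target? I read some starting material as standing in catalyst intermediate A. The noon run reads 4 % of it at 4.00 min and 4 % at 50.0 min, against a catalyst share, c(free catalyst) over c(starting material), of 4.33 %. For the flask that share is 2.17 %, so my conversion is 72.2 %.

The forecast agrees with this reckoning: conversion 72.2 % (70 % to 74.5 %), target 70 % (68 % to 72 %), catalyst intermediate A 2.2 % (0.8 % to 3.5 %). Its ground: “The partner is the limiting reagent”.

The flask gives conversion 72.2 %, target 70.0 % and catalyst intermediate A 2.17 %.

    catalyst intermediate C → free catalyst + target (k = 0.910 /s)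
    partner + catalyst intermediate A → catalyst intermediate B (k = 1.10 /M/s)
    catalyst intermediate B ⇌ released group + catalyst intermediate C (K = 0.440 M, k = 0.270 /s)
    starting material + free catalyst → catalyst intermediate A (k = 4.30 /M/s)

At 40.0 min the flask holds partner at 0 % of its charge, target at the partner ceiling, and catalyst intermediate A at 100 % of the catalyst charge, with starting material at 27.8 %. At 400 min the flask still gives 70.0 % of target. Now take the same flask with 0.21 M of partner. Its ceiling is 17.5 %, and adding the catalyst share gives a conversion of 19.7 %. That neighbour flask gives target 17.5 %, conversion 19.7 % and catalyst intermediate A 2.17 %, and its starting material stands at 80.3 %.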